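**Plan**

1. Labdane numbering is used throughout: ring A is C1–C5 and C10, ring B is C5–C10, C20 sits on C10, C19 (CH3) and C18 (CH2O) on C4, C17 on C8, and the chain C11–C16 on C9. The target is the ent-labdane in which H5, H9, O6, O8 and C18 lie anti to C20.
2. Retrosynthesis: the 13(16),14-diene goes back to a C13 alkyne (ethylene enyne metathesis) and a C13 aldehyde. The C6–O, C8–O, C5–H and C9–H bonds go back to a ring B 1,4-diene (C5=C6, C8=C9), and C9–C11 to an enol triflate coupling. Ring A is cut at C1–C10 and C4–C5.
3. Enabling feature: ring A shares only the C5–C10 edge with ring B, the oxygenated C6 and C9 flank that edge, and C8 and C10 each carry a methyl. Ring B therefore maps onto 2,6-dimethyl-1,4-benzoquinone (C6=O, C9=O), whose C5=C10 bond is the dienophile for a C1–C4 diene carrying C18 and C19.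
4. Forward: quinone (ring B) plus silyloxy diene close ring A in one catalytic enantioselective [4+2]. C6=O is then converted to the C5=C6 alkene and C9=O to the C8=C9 enol triflate, which receives C11–C13. Double hydroboration, alkyne formation, enyne metathesis, acetylation and desilylation finish the route.
5. Stereochemistry: C10 (absolute) comes from the chiral oxazaborolidinium catalyst, C4 from the E diene in the endo transition state, and C5, C6, C8 and C9 from hydroboration on the face opposite the C20 and C19 methyls.

Key step: step 4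

Assumption: the (S)-configured oxazaborolidinium ion is taken to leave the Re face of C10 of the bound quinone open (binding at O6, syn to C5–H), which leads to the C10 configuration of the target; if the first adduct proved antipodal, the (R)-catalyst would be used and nothing else would change.

**Step 1**
Reactants: 1 acrolein; 2 ethyl 2-(triphenyl-λ5-phosphanylidene)propanoate
Product: 3 ethyl (2E)-2-methylpenta-2,4-dienoate
Conditions: CH2Cl2, 0 °C → rt
Reagents that add atoms: none
Why: Wittig olefination with a stabilised α-methyl ylide should give the (E)-trisubstituted dienoate (ester trans to the vinyl group) under thermodynamic control of oxaphosphetane formation.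

**Step 2**
Reactants: 3 ethyl (2E)-2-methylpenta-2,4-dienoate
Product: 4 (2E)-2-methylpenta-2,4-dien-1-ol
Conditions: diisobutylaluminium hydride (Me2CHCH2)2AlH (2.2 equiv), CH2Cl2, –78 → 0 °C; aqueous KNaC4H4O6 work-up
Reagents that add atoms: none
Why: Hydride 1,2-reduction of the conjugated ester with two equivalents of the aluminium hydride at low temperature should stop at the allylic alcohol without touching the diene or its geometry.

**Step 3**
Reactants: 4 (2E)-2-methylpenta-2,4-dien-1-ol
Product: 5 triisopropyl{[(2E)-2-methylpenta-2,4-dien-1-yl]oxy}silane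
Conditions: (Me2CH)3SiCl, imidazole, DMF, rt
Reagents that add atoms: chlorotriisopropylsilane CC(C)[Si](Cl)(C(C)C)C(C)C
Why: Standard imidazole-promoted silylation of a primary alcohol; the triisopropylsilyl ether is chosen because it should survive the cationic Lewis acid of step 4, the hydride and base steps, and the dilute acid of step 11.

**Step 4**
Reactants: 5 triisopropyl{[(2E)-2-methylpenta-2,4-dien-1-yl]oxy}silane; 6 2,6-dimethyl-1,4-benzoquinone
Product: 7 cis-fused enedione (2,5,8a-trimethyl-5-{[(triisopropylsilyl)oxy]methyl}-4a,5,8,8a-tetrahydronaphthalene-1,4-dione; 4a-H, 5-CH3 and 8a-CH3 on one face)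
Conditions: N-protonated (S)-3,3-diphenyl-1-(2-methylphenyl)hexahydropyrrolo[1,2-c][1,3,2]oxazaborole, counter-ion (CF3SO2)2N– (from the oxazaborolidine and Tf2NH, 20 mol%), CH2Cl2, –78 → –20 °C
Reagents that add atoms: none
Why: The cationic oxazaborolidinium binds the more basic, unhindered C6 carbonyl oxygen of 6 (the one flanked by two ring C–H groups, with an α-C–H···O contact), which makes C10 the most electrophilic carbon, and diene 5 then adds through a concerted but asynchronous endo [4+2] transition state in which the bond from its unsubstituted terminus C1 to the methyl-bearing C10 runs ahead of the bond from the disubstituted terminus C4 to C5. The closest known reaction type is the chiral-oxazaborolidinium-catalysed quinone Diels–Alder reaction, together with the known reversal of regiochemistry of 2,6-dimethylbenzoquinone on Lewis-acid coordination. Ring A (C1–C2–C3–C4–C5–C10) is closed by the cycloaddition itself, both σ-bonds forming suprafacially on the diene and on the ring B alkene, which leaves the C2=C3 alkene as a helper to be removed in step 9. C5–H and the C10 methyl come out cis because the dienophile is a ring (Z) alkene, C4 is set by the E geometry of 5 in the endo arrangement (CH2OSi outside and hence anti to C20, the methyl inside and hence syn to C20), and the absolute sense comes from the catalyst, which leaves one face of the bound enone open. The step needs regioselectivity (C1 to C10, not to C5), endo and facial selectivity and mono-addition; these are secured by coordination at O6, by the preference of the quaternary-forming terminus C4 for the CH carbon C5 (no vicinal quaternary pair), by the twofold symmetry of 6 that makes its two ring alkenes equivalent, and by the lower dienophilicity of the enedione product.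

**Step 5**
Reactants: 7 cis-fused enedione
Product: 9 dienyl triflate (C5=C6–OTf; C7=C8; C9=O), via potassium dienolate 8 (not isolated)
Conditions: KN(SiMe3)2, THF, –78 °C; then PhNTf2, –78 → 0 °C
Reagents that add atoms: N-phenylbis(trifluoromethanesulfonimide) O=S(=O)(N(c1ccccc1)S(=O)(=O)C(F)(F)F)C(F)(F)F
Why: Enolate O-sulfonylation (enol triflate synthesis): because C7 is sp2 the C6 ketone can enolise only toward C5, the C8 methyl being the sole alternative and leading to a less stable exocyclic dienolate, so the C5=C6 enol triflate should form regiospecifically and the cis C5 stereocentre is deliberately erased for later resetting.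

**Step 6**
Reactants: 9 dienyl triflate
Product: 10 2,4-dienone (2,5,8a-trimethyl-5-{[(triisopropylsilyl)oxy]methyl}-8,8a-dihydronaphthalen-1(5H)-one; C5=C6, C7=C8, C9=O)
Conditions: Pd(OAc)2 (5 mol%), PPh3, HCO2H, Et3N, DMF, 60 °C
Reagents that add atoms: none
Why: Palladium-catalysed formate reduction of a vinyl triflate (oxidative addition, formate-to-hydride exchange with loss of CO2, reductive elimination) should replace OTf by H and leave the hindered dienone, the ring A alkene and the silyl ether untouched.

**Step 7**
Reactants: 10 2,4-dienone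
Product: 12 enol triflate (C8=C9–OTf; C5=C6; C2=C3), via lithium enolate 11 (not isolated)
Conditions: LiBH(CH(CH3)C2H5)3 (L-Selectride, 1.1 equiv), THF, –78 °C; then PhNTf2, –78 → 0 °C
Reagents that add atoms: N-phenylbis(trifluoromethanesulfonimide) O=S(=O)(N(c1ccccc1)S(=O)(=O)C(F)(F)F)C(F)(F)F
Why: Conjugate (1,4) hydride reduction of an α-methyl, β-unsubstituted enone by the bulky borohydride followed by enolate trapping as the triflate: hydride should go to C7 because C9 (flanked by quaternary C10 and the C8 methyl) and the fully substituted δ-carbon C5 are shielded, which gives the C8=C9 enolate and hence the skipped 1,4-diene triflate regiospecifically.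

**Step 8**
Reactants: 12 enol triflate; 13 2-vinyl-1,3-dioxolane
Product: 15 triene acetal (C11–C13 attached to C9; alkenes C2=C3/C5=C6/C8=C9), via alkylborane 14 (not isolated)
Conditions: 13, 9-BBN, THF, rt; then 12, PdCl2(dppf) (10 mol%), AsPh3, Cs2CO3, DMF/H2O, 50 °C
Reagents that add atoms: none
Why: B-alkyl Suzuki–Miyaura coupling: anti-Markovnikov hydroboration of the vinyl group of 13 gives a primary alkylborane that should transmetalate to the vinylpalladium species formed from the hindered triflate, forming the C9–C11 bond and delivering C11–C13 with C13 masked as an acetal.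

**Step 9**
Reactants: 15 triene acetal
Product: 16 diene acetal (C5=C6 and C8=C9 kept; ring A saturated)
Conditions: 2-nitrobenzenesulfonylhydrazide, Et3N, CH2Cl2, rt
Reagents that add atoms: none
Why: Diimide reduction (concerted syn transfer of two hydrogens) is very sensitive to substitution, so the cis-disubstituted C2=C3 alkene should be saturated while the trisubstituted C5=C6 and tetrasubstituted C8=C9 alkenes stay intact and unisomerised.

**Step 10**
Reactants: 16 diene acetal
Product: 18 6,8-diol acetal (trans-decalin; H5/H9/6-OH/8-OH anti to C20), via bis(alkylborane) 17 (not isolated)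
Conditions: BH3·THF (excess), THF, 0 → 45 °C; then NaOH, H2O2, 0 °C → rt
Reagents that add atoms: hydrogen peroxide OO
Why: Hydroboration–oxidation (syn addition, boron to the less hindered carbon, retention on oxidation): the trisubstituted C5=C6 bond should react first with B at C6 and H at C5 on the face opposite the axial C20 and C19 methyls, after which ring B is a half-chair whose C20 methyl shields the lower face of C8=C9, so B adds to C8 (C9 is blocked by quaternary C10) and H to C9 from the same open face, which sets H5, 6-OH, 8-OH and H9 anti to C20 and creates the trans ring fusion.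

**Step 11**
Reactants: 18 6,8-diol acetal
Product: 19 lactol (8-O–C13 six-membered hemiacetal; anomeric mixture)
Conditions: 1 M HCl, THF, rt
Reagents that add atoms: water O
Why: Acid-catalysed acetal hydrolysis frees the C13 aldehyde, which should close onto the tertiary 8-hydroxyl as a six-membered lactol; the hindered primary silyl ether and the tertiary alcohol are expected to tolerate dilute acid at room temperature.

**Step 12**
Reactants: 19 lactol
Product: 20 terminal alkyne (C13≡C14; 6,8-diol)
Conditions: dimethyl (1-diazo-2-oxopropyl)phosphonate, K2CO3, MeOH, 0 °C → rt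
Reagents that add atoms: dimethyl (1-diazo-2-oxopropyl)phosphonate COP(=O)(OC)C(=[N+]=[N-])C(C)=O
Why: Seyferth–Gilbert homologation with the Ohira–Bestmann reagent acts on the open hydroxy-aldehyde form of the lactol (methanolysis of the reagent, phosphonate olefination, loss of N2 and 1,2-shift) and should give the terminal alkyne without protection of the free hydroxyls.

**Step 13**
Reactants: 20 terminal alkyne
Product: 21 ent-18-(triisopropylsilyloxy)labda-13(16),14-diene-6α,8α-diol
Conditions: ethylene (1 atm), second-generation Grubbs catalyst (C46H65Cl2N2PRu, 10 mol%), toluene, 80 °C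
Reagents that add atoms: ethylene C=C
Why: Ethylene–alkyne cross enyne metathesis: the ruthenium methylidene adds across the terminal alkyne and the resulting vinylcarbene is cleaved by ethylene, which should convert C13≡C14 directly into the 2-substituted buta-1,3-diene (C13=C16, C14=C15) in the presence of the free alcohols.

**Step 14**
Reactants: 21 diene diol
Product: 22 ent-6α-acetoxy-18-(triisopropylsilyloxy)labda-13(16),14-dien-8α-ol
Conditions: Ac2O, pyridine, DMAP (cat.), CH2Cl2, rt
Reagents that add atoms: acetic anhydride CC(=O)OC(C)=O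
Why: Nucleophile-catalysed acylation should acetylate only the secondary equatorial 6-hydroxyl, since the 8-hydroxyl is tertiary and O18 is still silylated.

**Step 15**
Reactants: 22 silyl ether acetate
Product: 23 ent-6α-acetoxylabda-13(16),14-diene-8α,18-diol (target)
Conditions: HF·pyridine, pyridine, THF, 0 °C → rt
Reagents that add atoms: none
Why: Fluoride-induced Si–O cleavage under buffered, weakly acidic conditions should free the primary C18 hydroxyl without acetyl migration from O6, loss of the tertiary alcohol or damage to the diene.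

**Compound list**

1 | acrolein (prop-2-enal) | C=CC=O | starting material
2 | ethyl 2-(triphenyl-λ5-phosphanylidene)propanoate | CCOC(=O)C(C)=P(c1ccccc1)(c1ccccc1)c1ccccc1 | starting material
3 | ethyl (2E)-2-methylpenta-2,4-dienoate | C=C/C=C(\C)C(=O)OCC | intermediate
4 | (2E)-2-methylpenta-2,4-dien-1-ol | C=C/C=C(\C)CO | intermediate
5 | triisopropyl{[(2E)-2-methylpenta-2,4-dien-1-yl]oxy}silane | C=C/C=C(\C)CO[Si](C(C)C)(C(C)C)C(C)C | intermediate
6 | 2,6-dimethyl-1,4-benzoquinone | CC1=CC(=O)C=C(C)C1=O | starting material
7 | cis-fused enedione: 2,5,8a-trimethyl-5-{[(triisopropylsilyl)oxy]methyl}-4a,5,8,8a-tetrahydronaphthalene-1,4-dione; 4a-H, 5-CH3 and 8a-CH3 on one face, CH2OSi on the other (labdane: C6=O, C9=O, C7=C8, C2=C3) | O=C1[C@]2(C)CC=C[C@](C)(CO[Si](C(C)C)(C(C)C)C(C)C)[C@@H]2C(=O)C=C1C | intermediate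
8 | potassium dienolate of 7 (C5=C6–OK) | O=C1[C@]2(C)CC=C[C@](C)(CO[Si](C(C)C)(C(C)C)C(C)C)C2=C([O-])C=C1C.[K+] | intermediate
9 | 2,5,8a-trimethyl-1-oxo-5-{[(triisopropylsilyl)oxy]methyl}-1,5,8,8a-tetrahydronaphthalen-4-yl trifluoromethanesulfonate (labdane: C5=C6–OTf, C7=C8, C9=O, C2=C3; 5-CH3 cis to 8a-CH3) | O=C1[C@]2(C)CC=C[C@](C)(CO[Si](C(C)C)(C(C)C)C(C)C)C2=C(OS(=O)(=O)C(F)(F)F)C=C1C | intermediate
10 | 2,5,8a-trimethyl-5-{[(triisopropylsilyl)oxy]methyl}-8,8a-dihydronaphthalen-1(5H)-one (labdane: C5=C6, C7=C8, C9=O, C2=C3; 5-CH3 cis to 8a-CH3) | O=C1[C@]2(C)CC=C[C@](C)(CO[Si](C(C)C)(C(C)C)C(C)C)C2=CC=C1C | intermediate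
11 | lithium enolate from 10 (C8=C9–OLi, C5=C6, C2=C3) | [Li+].[O-]C=1[C@]2(C)CC=C[C@](C)(CO[Si](C(C)C)(C(C)C)C(C)C)C2=CCC=1C | intermediate
12 | 2,5,8a-trimethyl-5-{[(triisopropylsilyl)oxy]methyl}-3,5,8,8a-tetrahydronaphthalen-1-yl trifluoromethanesulfonate (labdane: C8=C9–OTf, C5=C6, C2=C3) | O=S(=O)(OC=1[C@]2(C)CC=C[C@](C)(CO[Si](C(C)C)(C(C)C)C(C)C)C2=CCC=1C)C(F)(F)F | intermediate
13 | 2-vinyl-1,3-dioxolane | C=CC1OCCO1 | starting material
14 | 9-[2-(1,3-dioxolan-2-yl)ethyl]-9-borabicyclo[3.3.1]nonane | C1COC(CCB2C3CCCC2CCC3)O1 | intermediate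
15 | 2-{2-[2,5,8a-trimethyl-5-{[(triisopropylsilyl)oxy]methyl}-3,5,8,8a-tetrahydronaphthalen-1-yl]ethyl}-1,3-dioxolane (18-silyloxy-14,15,16-trinor-ent-labda-2,5,8-trien-13-al ethylene acetal) | O1CCOC1CCC=1[C@]2(C)CC=C[C@](C)(CO[Si](C(C)C)(C(C)C)C(C)C)C2=CCC=1C | intermediate
16 | 2-{2-[2,5,8a-trimethyl-5-{[(triisopropylsilyl)oxy]methyl}-3,5,6,7,8,8a-hexahydronaphthalen-1-yl]ethyl}-1,3-dioxolane (18-silyloxy-14,15,16-trinor-ent-labda-5,8-dien-13-al ethylene acetal) | O1CCOC1CCC=1[C@]2(C)CCC[C@](C)(CO[Si](C(C)C)(C(C)C)C(C)C)C2=CCC=1C | intermediate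
17 | 6,8-bis(boranyl) adduct of 16 (B on C6 and C8, H on C5 and C9, all on the face opposite C20) | O1CCOC1CC[C@H]1[C@]2(C)CCC[C@](C)(CO[Si](C(C)C)(C(C)C)C(C)C)[C@H]2[C@H](B)C[C@]1(C)B | intermediate
18 | ent-6α,8α-dihydroxy-18-(triisopropylsilyloxy)-14,15,16-trinorlabdan-13-al ethylene acetal (trans-decalin; H5, H9, 6-OH, 8-OH and C18 anti to C20; C17 and C19 syn to C20) | O1CCOC1CC[C@H]1[C@]2(C)CCC[C@](C)(CO[Si](C(C)C)(C(C)C)C(C)C)[C@H]2[C@H](O)C[C@]1(C)O | intermediate
19 | lactol: ent-8α,13-epoxy-18-(triisopropylsilyloxy)-14,15,16-trinorlabdane-6α,13-diol (anomeric mixture) | OC1CC[C@H]2[C@]3(C)CCC[C@](C)(CO[Si](C(C)C)(C(C)C)C(C)C)[C@H]3[C@H](O)C[C@]2(C)O1 | intermediate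
20 | ent-18-(triisopropylsilyloxy)-15,16-dinorlabd-13-yne-6α,8α-diol | C#CCC[C@H]1[C@]2(C)CCC[C@](C)(CO[Si](C(C)C)(C(C)C)C(C)C)[C@H]2[C@H](O)C[C@]1(C)O | intermediate
21 | ent-18-(triisopropylsilyloxy)labda-13(16),14-diene-6α,8α-diol | C=CC(=C)CC[C@H]1[C@]2(C)CCC[C@](C)(CO[Si](C(C)C)(C(C)C)C(C)C)[C@H]2[C@H](O)C[C@]1(C)O | intermediate
22 | ent-6α-acetoxy-18-(triisopropylsilyloxy)labda-13(16),14-dien-8α-ol | C=CC(=C)CC[C@H]1[C@]2(C)CCC[C@](C)(CO[Si](C(C)C)(C(C)C)C(C)C)[C@H]2[C@H](OC(C)=O)C[C@]1(C)O | intermediate
23 | ent-6α-acetoxylabda-13(16),14-diene-8α,18-diol (6-OAc, 8-OH and 18-CH2OH anti to C20; trans-decalin) | C=CC(=C)CC[C@H]1[C@]2(C)CCC[C@](C)(CO)[C@H]2[C@H](OC(C)=O)C[C@]1(C)O | target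

**Step count and risks**

Total step count: 15. Longest linear sequence: 15 steps (1 → 23); 6 and 13 are purchased and enter in steps 4 and 8.

Most likely to fail:

1. Step 4. The cis-methyl group of 5 disfavours the s-cis conformer, so cycloaddition may be outrun by cationic oligomerisation of the diene, or facial discrimination by the catalyst may be poor. The fallback sets out from 4 and returns at 7, forming the same two bonds intramolecularly.
   - Mitsunobu etherification (PPh3, diisopropyl azodicarboxylate, THF) of 4 with commercial 2,6-dimethylhydroquinone at its unhindered hydroxyl should give 4-{[(2E)-2-methylpenta-2,4-dien-1-yl]oxy}-2,6-dimethylphenol F1.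
   - Oxidative dearomatisation with PhI(OAc)2 in methanol should give the mixed quinone monoketal F2, in which the diene hangs from the future O6.
   - On heating in toluene, the three-atom C6–O–C18 tether should enforce C4–C5/C1–C10 bonding and place C18 anti to C20, giving the tricyclic ketal cycloadduct F3.
   - Dilute aqueous acid should unmask the hydroxy enedione F4.
   - Silylation as in step 3 gives racemic 7, which is resolved by preparative chromatography on a chiral stationary phase before step 5.

2. Step 10. Hydroboration of the hindered tetrasubstituted C8=C9 bond may be slow or may deliver boron to C9 or to the lower face, and the tertiary borane may migrate on warming. The fallback sets out from 16 and returns at 18.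
   - Limited BH3·SMe2 at 0 °C followed by NaOH/H2O2 should hydroborate only the trisubstituted C5=C6 bond and give the 6-alcohol F5 (H5 and 6-OH set, C8=C9 intact).
   - A Schenck ene reaction (O2, visible light, tetraphenylporphyrin, CH2Cl2) should place oxygen on C8 from the face opposite C20 with abstraction of a C11 hydrogen, giving the allylic 8-hydroperoxide F6.
   - PPh3 reduces F6 in the same flask to the allylic 6,8-diol F7 (C9=C11 alkene).
   - Hydroxyl-directed hydrogenation with Crabtree's catalyst [Ir(cod)(PCy3)(py)]PF6 and H2 in CH2Cl2 should deliver hydrogen to C9 from the face of the 8-hydroxyl and give 18.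

3. Step 7. Hydride may attack the C9 carbonyl directly or over-reduce, and the skipped dienolate may equilibrate before it is trapped. The fallback sets out from 10 and returns at 12.
   - Copper hydride conjugate reduction with Stryker's reagent [(Ph3P)CuH]6 and Me3SiCl in THF should give the isolable trimethylsilyl enol ether F8 with exclusive 1,4-delivery.
   - MeLi in THF at 0 °C then regenerates lithium enolate 11 regiospecifically, and PhNTf2 gives 12.

**Further compounds**

F1 | step 4 | 4-{[(2E)-2-methylpenta-2,4-dien-1-yl]oxy}-2,6-dimethylphenol | Cc1cc(OC/C(C)=C/C=C)cc(C)c1O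
F2 | step 4 | 4-methoxy-2,6-dimethyl-4-{[(2E)-2-methylpenta-2,4-dien-1-yl]oxy}cyclohexa-2,5-dien-1-one | COC1(OC/C(C)=C/C=C)C=C(C)C(=O)C(C)=C1
F3 | step 4 | tricyclic ketal cycloadduct (racemic, one enantiomer drawn): C6(OCH3) bridged to C18 through oxygen, C9=O, C7=C8, C2=C3; C5–H, C10–CH3 and C4–CH3 cis | O=C1[C@]2(C)CC=C[C@]3(C)CO[C@](OC)(C=C1C)[C@H]23
F4 | step 4 | hydroxy enedione (racemic, one enantiomer drawn): 5-(hydroxymethyl)-2,5,8a-trimethyl-4a,5,8,8a-tetrahydronaphthalene-1,4-dione, stereochemistry as in 7 | O=C1[C@]2(C)CC=C[C@](C)(CO)[C@@H]2C(=O)C=C1C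
F5 | step 10 | ent-6α-hydroxy-18-(triisopropylsilyloxy)-14,15,16-trinorlabd-8-en-13-al ethylene acetal | O1CCOC1CCC=1[C@]2(C)CCC[C@](C)(CO[Si](C(C)C)(C(C)C)C(C)C)[C@H]2[C@H](O)CC=1C
F6 | step 10 | ent-8α-hydroperoxy-6α-hydroxy-18-(triisopropylsilyloxy)-14,15,16-trinorlabd-9(11)-en-13-al ethylene acetal | O1CCOC1CC=C1[C@]2(C)CCC[C@](C)(CO[Si](C(C)C)(C(C)C)C(C)C)[C@H]2[C@H](O)C[C@]1(C)OO
F7 | step 10 | ent-6α,8α-dihydroxy-18-(triisopropylsilyloxy)-14,15,16-trinorlabd-9(11)-en-13-al ethylene acetal | O1CCOC1CC=C1[C@]2(C)CCC[C@](C)(CO[Si](C(C)C)(C(C)C)C(C)C)[C@H]2[C@H](O)C[C@]1(C)O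
F8 | step 7 | trimethylsilyl enol ether of the 1,4-reduced dienone (C8=C9–OSiMe3, C5=C6, C2=C3) | C[Si](C)(C)OC=1[C@]2(C)CC=C[C@](C)(CO[Si](C(C)C)(C(C)C)C(C)C)C2=CCC=1C
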